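## Structural features

The target 17 (C23H30O7) is a tricyclic spirodienone. Ring A, a benzene ring with three adjacent methoxy groups, is ortho-fused through arene C1 and arene C2 to the seven-membered ring C (arene C1, C7, C8, C8′, C7′, C1′, arene C2), and C1′ is also C4 of ring B, a 2,6-dimethoxycyclohexa-2,5-dienone. Three contiguous stereocentres lie on ring C: C7 (R, benzylic hydroxyl), C8 (S, methyl) and C8′ (R, methyl). Each neighbouring pair is trans on the ring, and the C7/C8 pair has the pattern of a syn propionate aldol with an aryl aldehyde. C1′ is quaternary but not stereogenic, because the two arms of ring B are identical. The fragile groups are the cross-conjugated dienone (acceptor at C2′ and C6′, reducible, acid-sensitive) and the C7–O bond, which is benzylic and para to a methoxy group; the free C7 oxygen can also reach C2′ through a six-membered transition state under base. The real difficulty is C1′, a fully substituted carbon that carries a doubly ortho-substituted aryl group, closes a seven-membered ring and must hold ring B at the dienone oxidation level; the second difficulty is C8′, which has no neighbouring functional group. The key step uses the fact that C1′ stands para to the ring B carbonyl and bears only carbon substituents: it maps onto the C4 carbonyl carbon of a 2,6-dimethoxy-1,4-benzoquinone skeleton, which can act first as a carbonyl and then as a cation to form the bonds to arene C2 and to C7′.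

## Logic of the disconnections

17 to 16: the O–H bond at C7 is replaced by an O–Si bond. The C7 oxygen must be neither acidic nor nucleophilic during the organolithium and cation chemistry. The skeleton is unchanged; the forward step must free the alcohol without forming an alkoxide next to ring B.

16 to 15: the C8′–H bond and one C–H bond of the C8′ methyl group are removed, which leaves an exocyclic C8′=CH2. This is exactly what an allylsilane leaves behind after it has formed a C–C bond. One stereocentre disappears. The forward hydrogenation must place the new methyl group trans to the C8 methyl group and must leave the two ring B alkenes alone.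

15 to 8 and 10: the bonds arene C2–C1′ and C1′–C7′ are cut. Both end at the one carbon that is a carbonyl carbon in 10, so ring C and the quaternary centre are dismantled together and the molecule falls into two pieces of similar size, with ring B complete. The forward step demands that a metalated arene adds to a single, unambiguous carbonyl, that the adduct ionizes at C1′, and that the allylsilane closes a seven-membered ring faster than any oxygen captures the cation. Holding the second ring B carbonyl as a ketal in 10 meets the first two demands.

10 to 9: one C–O bond of the ketal carbon is cut, which returns ring B to an aromatic phenol. The gain is a cheap aromatic feedstock; the forward step is an oxidative dearomatization in methanol.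

8 to 6: the bonds C8′–C7′ and C8′–CH2Si are cut, both at the former ester carbon. Two identical one-carbon silyl nucleophiles then deliver the whole allylsilane in one operation. The forward step needs a non-basic nucleophile, because C8 is α to the ester.

6 to 5: the O–Si bond at C7 is cut. This only removes the protecting group; silylation of a hindered secondary alcohol needs a silyl triflate.

5 to 4: the acyl C–OMe bond is exchanged for the acyl C–N bond of the auxiliary. The exchange is placed before silylation, because the free β-hydroxyl assists mild cleavage at the exocyclic carbonyl.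

4 to 1 and 2: the C7–C8 bond is cut. This is the only C–C bond between the two stereocentres, and it reduces the chain to two commercial compounds. The forward aldol must set both centres (syn, absolute sense from the auxiliary of 1).

## Other disconnections considered

Alternative 1: The cut removes both methyl groups (C8′–CH3 and C8–CH3). In the forward direction the unsubstituted ring C aryl enone A1 would take a methyl group at C8′ from a methylzinc reagent under copper catalysis with a chiral phosphoramidite, and the zinc enolate would be C-methylated at C8 to give the trans-dimethyl ketone A2.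
- In favour: both methyl-bearing centres come from one catalytic, reagent-controlled operation, no auxiliary is consumed, and C8, being α to the ketone, can be equilibrated to the trans isomer. On control of C8′ this is the better plan, since the chosen route leaves C8′ to a substrate-controlled hydrogenation.
- Against, structure: A1 already contains C1′ and ring B, so the central difficulty is only moved to the synthesis of A1.
- Against, mechanism: A1 offers the methyl nucleophile three acceptor positions and two carbonyls, zinc enolates of aryl ketones alkylate slowly, and A2 must afterwards be reduced at C7 on the face syn to the C8 methyl group without touching the ring B carbonyl.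
- Step economy: the key step itself is shorter than the aldol sequence of the chosen plan, but A1 needs its own multi-step synthesis and A2 needs a further reduction, so the total is expected to be longer.

Alternative 2: The cut removes four carbons of ring B (C1′–C6′ and C2′=C3′, with the C1′–C2′ bond kept as a formyl group). In the forward direction the enamine or enolate of the ring C aldehyde A3 would add through C1′ to the vinyl ketone A4, and aldol condensation of the methoxymethyl carbon with the formyl group would close ring B as the spiro cyclohexenone A5.
- In favour: no carbocation and no organolithium are involved, and all three stereocentres of ring C are in place before ring B exists, so the late hydrogenation of the chosen plan is avoided; on this point it is the better plan. The two stereocentres created in A5 need no control, which is equal to the chosen plan, where C1′ is never stereogenic.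
- Against, structure: A3 needs a separate construction of the seven-membered ring with a benzylic formyl group, and A5 is two hydrogens short of the dienone.
- Against, mechanism: the conjugate addition must create the quaternary C1′ from a hindered α-aryl aldehyde, and A4 is an electron-rich α-alkoxy enone that is a poor and polymerization-prone acceptor.
- Step economy: a regioselective dehydrogenation and the desilylation follow the annulation and several steps precede it; the chosen plan brings ring B at its final oxidation level in one step from a phenol.

Alternative 3: The cut runs through arene C1–C7 and arene C2–C1′, so that ring A is inserted into the C7–C1′ bond of a five-membered keto ester. In the forward direction fluoride would release the aryne from the silyl triflate A6. The enolate carbon of the keto ester A7 would add to the aryne carbon remote from methoxy, the resulting aryl anion would attack the ketone, and fragmentation of the cyclobutoxide would give the benzo-fused seven-membered keto ester A8.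
- In favour: ring C and both aryl–carbon bonds form in one convergent step, the methoxy group next to the aryne controls the regiochemistry, and both methyl stereocentres are fixed from the start in a ketone whose two α-positions are equivalent. On C8/C8′ control it is the better plan and on convergence it is the equal of the chosen one.
- Against, structure: A8 has a ketone at C1′ and an ester at C7. C1′ must still receive two C–C bonds to become the spiro dienone, and C7 must be changed from C–CO2Me to C–OH with the 7R configuration.
- Against, mechanism: the insertion is well founded, but it does nothing for the quaternary centre, which is the hardest part of the target.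
- Step economy: the redox and functional-group changes after A8 make the route clearly longer than the chosen one.

Key step: step 6

Remarks on the chemistry:
- Locants in the text are lignan-type (C7, C8, C8′, C7′, C1′; rings A, B, C). Systematic names use benzo[7]annulene numbering, where C5 = C1′, C6 = C7′, C7 = C8′, C8 = C8 and C9 = C7.
- The electrophile for C1′ is 10, the C1 dimethyl ketal of 2,6-dimethoxy-1,4-benzoquinone, and not the free quinone. In the free quinone the C4 carbonyl is conjugated with both methoxy groups and is the less electrophilic one, so attack at the methoxy-flanked C1 carbonyl and electron transfer from the aryllithium to the quinone are both to be expected. In 10 the C4 carbonyl is the only carbonyl, and its adduct ionizes far more easily, because the C1′ cation is a doubly vinylogous oxocarbenium ion rather than an acyl-substituted cation. The bonds formed, the ring closed and the skeletons of 8 and 15 are unchanged.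
- Assumption: 10 is treated as not purchasable and is made in one step from commercial 9.
- The auxiliary is removed before silylation, and the final desilylation is run without base; both changes protect C8 and the dienone.

## Route

Step 1
Reactants: 1 (R)-4-benzyl-3-propionyloxazolidin-2-one; 2 2-bromo-3,4,5-trimethoxybenzaldehyde
Product: 4 (R)-4-benzyl-3-[(2R,3R)-3-(2-bromo-3,4,5-trimethoxyphenyl)-3-hydroxy-2-methylpropanoyl]oxazolidin-2-one, via Z-boron enolate 3 (not isolated)
Conditions: Bu2BOTf, i-Pr2NEt, CH2Cl2, 0 °C; then 2, −78 → 0 °C; then pH 7 buffer, MeOH, H2O2, 0 °C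
Reagents that add atoms: none
Why: Evans syn aldol: the Z-dibutylboron enolate should react through a closed Zimmerman–Traxler chair on the face away from the benzyl group, which sets the (2R,3R) syn pair, that is C7 (R) and C8 (S after the later change of substituents).

Step 2
Reactants: 4 (R)-4-benzyl-3-[(2R,3R)-3-(2-bromo-3,4,5-trimethoxyphenyl)-3-hydroxy-2-methylpropanoyl]oxazolidin-2-one
Product: 5 methyl (2R,3R)-3-(2-bromo-3,4,5-trimethoxyphenyl)-3-hydroxy-2-methylpropanoate
Conditions: MeMgBr, MeOH, CH2Cl2, 0 °C
Reagents that add atoms: methanol, CO
Why: Transesterification of the imide by MeOMgBr formed in the flask: magnesium bound between the free β-hydroxyl and the exocyclic carbonyl should direct methoxide to that carbonyl, and the weak base at 0 °C should cause neither retro-aldol cleavage nor epimerization at C8.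

Step 3
Reactants: 5 methyl (2R,3R)-3-(2-bromo-3,4,5-trimethoxyphenyl)-3-hydroxy-2-methylpropanoate
Product: 6 methyl (2R,3R)-3-(2-bromo-3,4,5-trimethoxyphenyl)-3-[(tert-butyldimethylsilyl)oxy]-2-methylpropanoate
Conditions: TBSOTf, 2,6-lutidine, CH2Cl2, −78 → 0 °C
Reagents that add atoms: tert-butyldimethylsilyl triflate, CC(C)(C)[Si](C)(C)OS(=O)(=O)C(F)(F)F
Why: Silylation of a hindered secondary alcohol with a silyl triflate and a hindered pyridine base, which is not basic enough to touch C8.

Step 4
Reactants: 6 methyl (2R,3R)-3-(2-bromo-3,4,5-trimethoxyphenyl)-3-[(tert-butyldimethylsilyl)oxy]-2-methylpropanoate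
Product: 8 tert-butyl{[(1R,2S)-1-(2-bromo-3,4,5-trimethoxyphenyl)-2-methyl-3-[(trimethylsilyl)methyl]but-3-en-1-yl]oxy}dimethylsilane, via tertiary carbinol 7 (not isolated)
Conditions: Me3SiCH2MgCl, CeCl3, THF, −78 °C → rt; aq. NH4Cl; then silica gel, CH2Cl2, rt
Reagents that add atoms: (trimethylsilyl)methylmagnesium chloride, C[Si](C)(C)C[Mg]Cl
Why: Double addition of the weakly basic organocerium reagent to the ester should give the bis(β-silyl) carbinol, and its acid-promoted Peterson elimination on silica should give the 2-substituted allylsilane. The cerium reagent should not enolize the ester or the intermediate ketone, so C8 is kept, and the aryl bromide is inert.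

Step 5
Reactants: 9 3,4,5-trimethoxyphenol
Product: 10 3,4,4,5-tetramethoxycyclohexa-2,5-dien-1-one
Conditions: PhI(OAc)2, MeOH, 0 °C
Reagents that add atoms: methanol, CO
Why: Oxidative dearomatization of a para-alkoxyphenol with a trivalent iodine reagent: methanol should add at the methoxy-bearing para carbon and give the quinone monoketal, in which the former C4 carbonyl of the quinone skeleton is the only carbonyl.

Step 6
Reactants: 8 tert-butyl{[(1R,2S)-1-(2-bromo-3,4,5-trimethoxyphenyl)-2-methyl-3-[(trimethylsilyl)methyl]but-3-en-1-yl]oxy}dimethylsilane; 10 3,4,4,5-tetramethoxycyclohexa-2,5-dien-1-one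
Product: 15 (8S,9R)-9-[(tert-butyldimethylsilyl)oxy]-2,3,3′,4,5′-pentamethoxy-8-methyl-7-methylidene-6,7,8,9-tetrahydrospiro[benzo[7]annulene-5,1′-cyclohexa[2,5]dien]-4′-one, via aryllithium 11 (not isolated), via lithium alkoxide 12 (not isolated), via silyl ether 13 (not isolated), via spiro ketal 14 (not isolated)
Conditions: n-BuLi, THF, −78 °C; then 10 (0.95 equiv), −78 °C; then CH2Cl2 (high dilution), 2,6-di-tert-butyl-4-methylpyridine, TMSOTf, −78 → −30 °C; then aq. oxalic acid, THF, 0 °C
Reagents that add atoms: water, O
Why: Proposed new method: bromine–lithium exchange on 8 should be faster than any deprotonation at −78 °C and give 11, which adds 1,2 to the only carbonyl of 10 (arene C2–C1′) to give 12; this half is the established addition of aryllithiums to quinone monoketals. TMSOTf should silylate the alkoxide to 13 and then ionize the C1′–O bond, because that cation is stabilized by ring A and by both β-methoxy groups, whereas ionization at the ketal carbon would give a cross-conjugated cation without this help. The terminal alkene carbon of the allylsilane then attacks C1′ (C1′–C7′), and the β-silyl cation gives up silicon to triflate, which returns TMSOTf and leaves the exocyclic methylene; the closest known reaction type is the silyl-triflate-promoted Hosomi–Sakurai allylation of acetals and of ionizable silyl ethers, here intramolecular. Ring C closes in a seven-membered mode that is endo with respect to the allylsilane π bond (both alkene carbons become ring atoms) and exo with respect to the π system of ring B. No stereocentre is created, since C1′ carries two identical arms and C7 and C8 are not touched. The step needs C–C closure at C1′ and not at the methoxy-bearing termini of the cation, which would require a bridged medium ring, and not capture by the C7 oxygen, which is hindered by the TBS group and should be reversible under the Lewis acid; high dilution and a slight deficit of 10 suppress intermolecular allylation. The hindered pyridine removes traces of triflic acid that would protodesilylate the allylsilane or move the new double bond, and silicon rules out proton loss toward C8. Aqueous oxalic acid finally hydrolyses the doubly allylic ketal of 14 to the dienone 15.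

Step 7
Reactants: 15 (8S,9R)-9-[(tert-butyldimethylsilyl)oxy]-2,3,3′,4,5′-pentamethoxy-8-methyl-7-methylidene-6,7,8,9-tetrahydrospiro[benzo[7]annulene-5,1′-cyclohexa[2,5]dien]-4′-one
Product: 16 (7R,8S,9R)-9-[(tert-butyldimethylsilyl)oxy]-2,3,3′,4,5′-pentamethoxy-7,8-dimethyl-6,7,8,9-tetrahydrospiro[benzo[7]annulene-5,1′-cyclohexa[2,5]dien]-4′-one
Conditions: Mn(dpm)3 (dpm = 2,2,6,6-tetramethylheptane-3,5-dionate, cat.), PhSiH3, t-BuOOH, i-PrOH, rt, argon
Reagents that add atoms: none
Why: Mukaiyama-type hydrogen-atom-transfer hydrogenation: a manganese hydride should give a hydrogen atom to the terminal CH2, and the tertiary C8′ radical should take its second hydrogen so that the new methyl group ends pseudo-equatorial and trans to the C8 methyl group (C8′ R), the thermodynamic-type outcome that surface hydrogenation would not be expected to give. The 1,1-disubstituted alkene is the fastest acceptor, while the ring B alkenes are trisubstituted and their hydrogen-accepting carbon is next to the quaternary C1′.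

Step 8
Reactants: 16 (7R,8S,9R)-9-[(tert-butyldimethylsilyl)oxy]-2,3,3′,4,5′-pentamethoxy-7,8-dimethyl-6,7,8,9-tetrahydrospiro[benzo[7]annulene-5,1′-cyclohexa[2,5]dien]-4′-one
Product: 17 (7R,8S,9R)-9-hydroxy-2,3,3′,4,5′-pentamethoxy-7,8-dimethyl-6,7,8,9-tetrahydrospiro[benzo[7]annulene-5,1′-cyclohexa[2,5]dien]-4′-one
Conditions: HF·pyridine, pyridine, THF, 0 °C → rt
Reagents that add atoms: none
Why: Fluoride cleavage of the silyl ether under buffered conditions: no alkoxide is formed, so the C7 oxygen should not add to C2′ of the dienone, and the medium is too weakly acidic to ionize the benzylic C7–O bond.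

## Compound list

1 | (R)-4-benzyl-3-propionyloxazolidin-2-one | CCC(=O)N1[C@H](Cc2ccccc2)COC1=O | starting material
2 | 2-bromo-3,4,5-trimethoxybenzaldehyde | COc1cc(C=O)c(Br)c(OC)c1OC | starting material
3 | (R,Z)-4-benzyl-3-{1-[(dibutylboranyl)oxy]prop-1-en-1-yl}oxazolidin-2-one | C/C=C(\OB(CCCC)CCCC)N1[C@H](Cc2ccccc2)COC1=O | intermediate (not isolated)
4 | (R)-4-benzyl-3-[(2R,3R)-3-(2-bromo-3,4,5-trimethoxyphenyl)-3-hydroxy-2-methylpropanoyl]oxazolidin-2-one | O=C(N1[C@H](Cc2ccccc2)COC1=O)[C@H](C)[C@@H](O)c1cc(OC)c(OC)c(OC)c1Br | intermediate
5 | methyl (2R,3R)-3-(2-bromo-3,4,5-trimethoxyphenyl)-3-hydroxy-2-methylpropanoate | COC(=O)[C@H](C)[C@@H](O)c1cc(OC)c(OC)c(OC)c1Br | intermediate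
6 | methyl (2R,3R)-3-(2-bromo-3,4,5-trimethoxyphenyl)-3-[(tert-butyldimethylsilyl)oxy]-2-methylpropanoate | COC(=O)[C@H](C)[C@@H](O[Si](C)(C)C(C)(C)C)c1cc(OC)c(OC)c(OC)c1Br | intermediate
7 | (3R,4R)-4-(2-bromo-3,4,5-trimethoxyphenyl)-4-[(tert-butyldimethylsilyl)oxy]-3-methyl-1-(trimethylsilyl)-2-[(trimethylsilyl)methyl]butan-2-ol | C[Si](C)(C)CC(O)(C[Si](C)(C)C)[C@H](C)[C@@H](O[Si](C)(C)C(C)(C)C)c1cc(OC)c(OC)c(OC)c1Br | intermediate (not isolated)
8 | tert-butyl{[(1R,2S)-1-(2-bromo-3,4,5-trimethoxyphenyl)-2-methyl-3-[(trimethylsilyl)methyl]but-3-en-1-yl]oxy}dimethylsilane | C[Si](C)(C)CC(=C)[C@H](C)[C@@H](O[Si](C)(C)C(C)(C)C)c1cc(OC)c(OC)c(OC)c1Br | intermediate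
9 | 3,4,5-trimethoxyphenol | COc1cc(O)cc(OC)c1OC | starting material
10 | 3,4,4,5-tetramethoxycyclohexa-2,5-dien-1-one | COC1=CC(=O)C=C(OC)C1(OC)OC | intermediate
11 | {2-[(1R,2S)-1-[(tert-butyldimethylsilyl)oxy]-2-methyl-3-[(trimethylsilyl)methyl]but-3-en-1-yl]-4,5,6-trimethoxyphenyl}lithium | C[Si](C)(C)CC(=C)[C@H](C)[C@@H](O[Si](C)(C)C(C)(C)C)c1cc(OC)c(OC)c(OC)c1[Li] | intermediate (not isolated)
12 | lithium 1-{2-[(1R,2S)-1-[(tert-butyldimethylsilyl)oxy]-2-methyl-3-[(trimethylsilyl)methyl]but-3-en-1-yl]-4,5,6-trimethoxyphenyl}-3,4,4,5-tetramethoxycyclohexa-2,5-dien-1-olate | C[Si](C)(C)CC(=C)[C@H](C)[C@@H](O[Si](C)(C)C(C)(C)C)c1cc(OC)c(OC)c(OC)c1C1(O[Li])C=C(OC)C(OC)(OC)C(OC)=C1 | intermediate (not isolated)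
13 | tert-butyl{[(1R,2S)-2-methyl-1-{3,4,5-trimethoxy-2-[3,4,4,5-tetramethoxy-1-(trimethylsilyloxy)cyclohexa-2,5-dien-1-yl]phenyl}-3-[(trimethylsilyl)methyl]but-3-en-1-yl]oxy}dimethylsilane | C[Si](C)(C)CC(=C)[C@H](C)[C@@H](O[Si](C)(C)C(C)(C)C)c1cc(OC)c(OC)c(OC)c1C1(O[Si](C)(C)C)C=C(OC)C(OC)(OC)C(OC)=C1 | intermediate (not isolated)
14 | tert-butyl{[(8S,9R)-2,3,3′,4,4′,4′,5′-heptamethoxy-8-methyl-7-methylidene-6,7,8,9-tetrahydrospiro[benzo[7]annulene-5,1′-cyclohexa[2,5]dien]-9-yl]oxy}dimethylsilane | COC1=CC2(C=C(OC)C1(OC)OC)CC(=C)[C@H](C)[C@@H](O[Si](C)(C)C(C)(C)C)c1cc(OC)c(OC)c(OC)c12 | intermediate (not isolated)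
15 | (8S,9R)-9-[(tert-butyldimethylsilyl)oxy]-2,3,3′,4,5′-pentamethoxy-8-methyl-7-methylidene-6,7,8,9-tetrahydrospiro[benzo[7]annulene-5,1′-cyclohexa[2,5]dien]-4′-one | COC1=CC2(C=C(OC)C1=O)CC(=C)[C@H](C)[C@@H](O[Si](C)(C)C(C)(C)C)c1cc(OC)c(OC)c(OC)c12 | intermediate
16 | (7R,8S,9R)-9-[(tert-butyldimethylsilyl)oxy]-2,3,3′,4,5′-pentamethoxy-7,8-dimethyl-6,7,8,9-tetrahydrospiro[benzo[7]annulene-5,1′-cyclohexa[2,5]dien]-4′-one | COC1=CC2(C=C(OC)C1=O)C[C@@H](C)[C@H](C)[C@@H](O[Si](C)(C)C(C)(C)C)c1cc(OC)c(OC)c(OC)c12 | intermediate
17 | (7R,8S,9R)-9-hydroxy-2,3,3′,4,5′-pentamethoxy-7,8-dimethyl-6,7,8,9-tetrahydrospiro[benzo[7]annulene-5,1′-cyclohexa[2,5]dien]-4′-one (CNP0288561.1) | COC1=CC2(C=C(OC)C1=O)C[C@@H](C)[C@H](C)[C@@H](O)c1cc(OC)c(OC)c(OC)c12 | target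

## Step count and least certain steps

Total: 8 steps. Longest linear sequence: 7 steps (steps 1–4 and 6–8, from 1 and 2); step 5 is a one-step side branch.

Step 6 (bears the label "Proposed new method:"). The most likely failure is ionization at the ketal carbon of 13 instead of at C1′, followed by an aryl shift or by simple loss of the ketal. A second possibility is that the well-stabilized C1′ cation is dealkylated at a methoxy group before the seven-membered closure takes place. Migration of the TBS group from the C7 oxygen to the aryl carbanion is also possible if 11 is allowed to warm. The fallback uses known chemistry, sets out from 8 and returns at 15. Suzuki–Miyaura coupling of 8 with commercial 2,6-dimethoxy-4-(4,4,5,5-tetramethyl-1,3,2-dioxaborolan-2-yl)phenol (Pd(OAc)2, SPhos, K3PO4, toluene/H2O, 90 °C) should form the arene C2–C1′ bond and give the biaryl phenol F1. Oxidative dearomatization of the biaryl phenol F1 with PhI(OAc)2 in (CF3)2CHOH at −20 °C, with capture of the para carbon by the tethered allylsilane, should then form C1′–C7′ and give 15. This costs one more step and an oxidant, but both operations are established reaction types.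

Step 7. Two processes may interfere: reduction of the ring B alkenes by the same hydrogen-atom-transfer manifold, since each would give a radical stabilized by the carbonyl and a methoxy group, and insufficient facial selectivity at the C8′ radical in a flexible seven-membered ring. The fallback sets out from 14 and returns at 16. The work-up of step 6 is changed (Et3N, aq. NaHCO3, no acid) so that 14 is isolated. The same hydrogenation on 14, where ring B is a bis(enol ether) ketal without an acceptor carbonyl, should give the saturated spiro ketal F2, and aqueous oxalic acid should then convert the saturated spiro ketal F2 into 16.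

Step 8. Addition of the freed C7 oxygen to C2′ of the dienone (six-membered oxa-bridge), or acid-induced ionization of the activated benzylic C7–O bond with loss of configuration, may compete with simple desilylation. The fallback sets out from 14 and returns at 17. 14 is isolated and hydrogenated as in the fallback to step 7 to give the saturated spiro ketal F2. Bu4NF in THF then removes the silyl group while ring B is still a ketal and offers no acceptor, which should give the hydroxy ketal F3. Brief treatment of the hydroxy ketal F3 with aqueous oxalic acid unveils the dienone last and gives 17.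

Step 4. The second addition may stall at the ketone stage because of the α-branch and the neighbouring silyloxy group, or the allylsilane may be protodesilylated during the acid-promoted elimination. The fallback sets out from 6 and returns at 8. Me3SiCH2Li (2 equiv, pentane/THF, −78 °C) should convert 6 into the β-ketosilane F4, which is held as its enolate and so does not add a second time. Wittig methylenation of the β-ketosilane F4 with salt-free Ph3P=CH2 (THF, 0 °C) should give 8; the acidic position of F4 is the silylated CH2, which shields C8 from epimerization.

## Further compounds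

F1 | step 6 | 2′-[(1R,2S)-1-[(tert-butyldimethylsilyl)oxy]-2-methyl-3-[(trimethylsilyl)methyl]but-3-en-1-yl]-3,4′,5,5′,6′-pentamethoxy-[1,1′-biphenyl]-4-ol | C[Si](C)(C)CC(=C)[C@H](C)[C@@H](O[Si](C)(C)C(C)(C)C)c1cc(OC)c(OC)c(OC)c1-c1cc(OC)c(O)c(OC)c1
F2 | step 7 | tert-butyl{[(7R,8S,9R)-2,3,3′,4,4′,4′,5′-heptamethoxy-7,8-dimethyl-6,7,8,9-tetrahydrospiro[benzo[7]annulene-5,1′-cyclohexa[2,5]dien]-9-yl]oxy}dimethylsilane | COC1=CC2(C=C(OC)C1(OC)OC)C[C@@H](C)[C@H](C)[C@@H](O[Si](C)(C)C(C)(C)C)c1cc(OC)c(OC)c(OC)c12
F3 | step 8 | (7R,8S,9R)-2,3,3′,4,4′,4′,5′-heptamethoxy-7,8-dimethyl-6,7,8,9-tetrahydrospiro[benzo[7]annulene-5,1′-cyclohexa[2,5]dien]-9-ol | COC1=CC2(C=C(OC)C1(OC)OC)C[C@@H](C)[C@H](C)[C@@H](O)c1cc(OC)c(OC)c(OC)c12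
F4 | step 4 | (3R,4R)-4-(2-bromo-3,4,5-trimethoxyphenyl)-4-[(tert-butyldimethylsilyl)oxy]-3-methyl-1-(trimethylsilyl)butan-2-one | C[Si](C)(C)CC(=O)[C@H](C)[C@@H](O[Si](C)(C)C(C)(C)C)c1cc(OC)c(OC)c(OC)c1Br
A1 | alternative 1 | 2,3,3′,4,5′-pentamethoxyspiro[benzo[7]annulene-5,1′-cyclohexa[2,5]diene]-4′,9(6H)-dione | COC1=CC2(C=C(OC)C1=O)CC=CC(=O)c1cc(OC)c(OC)c(OC)c12
A2 | alternative 1 | (7R,8S)-2,3,3′,4,5′-pentamethoxy-7,8-dimethyl-7,8-dihydrospiro[benzo[7]annulene-5,1′-cyclohexa[2,5]diene]-4′,9(6H)-dione | COC1=CC2(C=C(OC)C1=O)C[C@@H](C)[C@H](C)C(=O)c1cc(OC)c(OC)c(OC)c12
A3 | alternative 2 | (7R,8S,9R)-9-[(tert-butyldimethylsilyl)oxy]-2,3,4-trimethoxy-7,8-dimethyl-6,7,8,9-tetrahydro-5H-benzo[7]annulene-5-carbaldehyde (C5 epimers) | O=CC1C[C@@H](C)[C@H](C)[C@@H](O[Si](C)(C)C(C)(C)C)c2cc(OC)c(OC)c(OC)c12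
A4 | alternative 2 | 1,3-dimethoxybut-3-en-2-one | COCC(=O)C(=C)OC
A5 | alternative 2 | (7R,8S,9R)-9-[(tert-butyldimethylsilyl)oxy]-2,3,3′,4,5′-pentamethoxy-7,8-dimethyl-6,7,8,9-tetrahydrospiro[benzo[7]annulene-5,1′-cyclohex[2]en]-4′-one (epimers at C1′ and C5′) | COC1=CC2(CC(OC)C1=O)C[C@@H](C)[C@H](C)[C@@H](O[Si](C)(C)C(C)(C)C)c1cc(OC)c(OC)c(OC)c12
A6 | alternative 3 | 3,4,5-trimethoxy-2-(trimethylsilyl)phenyl trifluoromethanesulfonate | COc1cc(OS(=O)(=O)C(F)(F)F)c([Si](C)(C)C)c(OC)c1OC
A7 | alternative 3 | methyl (4R,5S)-4,5-dimethyl-2-oxocyclopentane-1-carboxylate (C1 epimers) | O=C1C[C@@H](C)[C@H](C)C1C(=O)OC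
A8 | alternative 3 | methyl (6S,7R)-1,2,3-trimethoxy-6,7-dimethyl-9-oxo-6,7,8,9-tetrahydro-5H-benzo[7]annulene-5-carboxylate (C5 epimers) | O=C1C[C@@H](C)[C@H](C)C(C(=O)OC)c2cc(OC)c(OC)c(OC)c12
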